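Assumption: the target has no stereocentre, so it is one achiral compound; the chiral intermediates are racemic and their stereocentres are erased before the end.

**Retrosynthetic overview**
- Only the pyranone ring (ring C) is built; rings A and B are bought as 3,4,5-trimethoxyphenol and trans-4-methoxy-β-nitrostyrene.
- The target ⇐ 2-aryl-3-nitro-2H-chromene: alkaline peroxide unmasks the nitro-bearing C3 to the C3–OH/C4=O unit (Nef-type).
- The nitrochromene ⇐ 2,3-dihydroxy-4,5,6-trimethoxybenzaldehyde + the nitrostyrene in one operation. O1–C2 forms by oxa-Michael addition; the key C3–C4 bond forms when the nitronate carbon, a masked acyl anion (the future C3–O carbon), attacks the aldehyde carbon (the future C4=O). In the 3,4-dione tautomer of the target these are two adjacent carbonyl carbons.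
- The aldehyde ⇐ 3,4,5-trimethoxycatechol (formylation at its only free position) ⇐ 3,4,5-trimethoxyphenol (ortho-hydroxylation).

**Step 1**
Reactants: 1 3,4,5-trimethoxyphenol
Product: 3 3,4,5-trimethoxybenzene-1,2-diol, via 3,4,5-trimethoxy-1,2-benzoquinone 2 (not isolated)
Conditions: IBX (1.2 equiv), DMF, rt, 2 h; then aq Na2S2O4 (3 equiv), EtOAc, rt, under N2
Reagents that add atoms: IBX (2-iodoxybenzoic acid), OI1(=O)OC(=O)c2ccccc12
Why: IBX ortho-oxygenation of an electron-rich phenol delivers oxygen from the aryloxy-iodane to a free ortho carbon (the two ortho positions of 1 are equivalent) to give o-quinone 2, which dithionite reduces in the same flask to the catechol; no stereocentre is formed.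

**Step 2**
Reactants: 3 3,4,5-trimethoxybenzene-1,2-diol
Product: 5 2,3-dihydroxy-4,5,6-trimethoxybenzaldehyde, via α-chloro ether 4 (not isolated)
Conditions: Cl2CHOMe (1.3 equiv), TiCl4 (3 equiv), CH2Cl2, −10 → 0 °C, 1 h; then 1 M aq HCl, 0 °C → rt
Reagents that add atoms: dichloromethyl methyl ether, COC(Cl)Cl; water, O
Why: Rieche formylation (Friedel–Crafts type) can only occur at the single remaining ring C–H, which is ortho to a titanium-bound phenoxide and a methoxy group and para to another methoxy group, and aqueous acid hydrolyses the α-chloro ether 4 to the aldehyde; no stereocentre remains.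

**Step 3**
Reactants: 5 2,3-dihydroxy-4,5,6-trimethoxybenzaldehyde; 6 (E)-1-methoxy-4-(2-nitroethenyl)benzene (trans-4-methoxy-β-nitrostyrene)
Product: 8 rac-5,6,7-trimethoxy-2-(4-methoxyphenyl)-3-nitro-2H-chromen-8-ol, via 3-nitrochroman-4-ol 7 (not isolated)
Conditions: 6 (1.5 equiv), DABCO (0.5 equiv), MeCN (1 M), 50 °C, N2, 12–24 h
Reagents that add atoms: none
Why: Tandem oxa-Michael/Henry (nitro-aldol)/dehydration: the 2-phenoxide adds to the nitroalkene and the resulting nitronate, a masked acyl anion at the future C3, closes onto the aldehyde carbon (future C4) in a 6-membered ring, while addition through the 3-OH is reversible and cannot cyclise, so the unprotected catechol is tolerated; the new C2 stereocentre is racemic and is erased in step 4.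

**Step 4**
Reactants: 8 rac-5,6,7-trimethoxy-2-(4-methoxyphenyl)-3-nitro-2H-chromen-8-ol
Product: 11 target, via nitro-epoxide 9 (not isolated), via 4-hydroperoxychroman-3-one 10 (not isolated)
Conditions: 30% aq H2O2 (6 equiv), NaOH (4 equiv), MeOH–THF (1:1), 0 °C → rt, 2 h; then 1 M aq HCl to pH 3
Reagents that add atoms: hydrogen peroxide, OO
Why: Weitz–Scheffer epoxidation of the nitroalkene gives 9, hydroperoxide opens it at benzylic C4 while nitrite leaves from C3 (a Nef-type unmasking that turns the nitro carbon into a carbonyl), and Kornblum–DeLaMare collapse of 10 gives the 3,4-dione, which enolises to the flavonol, a product class that survives alkaline peroxide as in the Algar–Flynn–Oyamada reaction; all stereocentres vanish.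

**Compound list**
1 | 3,4,5-trimethoxyphenol | COc1cc(O)cc(OC)c1OC | starting material
2 | 3,4,5-trimethoxy-1,2-benzoquinone | COC1=CC(=O)C(=O)C(OC)=C1OC | intermediate
3 | 3,4,5-trimethoxybenzene-1,2-diol | COc1cc(O)c(O)c(OC)c1OC | intermediate
4 | 6-[chloro(methoxy)methyl]-3,4,5-trimethoxybenzene-1,2-diol (racemic, transient) | COC(Cl)c1c(O)c(O)c(OC)c(OC)c1OC | intermediate
5 | 2,3-dihydroxy-4,5,6-trimethoxybenzaldehyde | COc1c(OC)c(OC)c(C=O)c(O)c1O | intermediate
6 | (E)-1-methoxy-4-(2-nitroethenyl)benzene | COc1ccc(/C=C/[N+](=O)[O-])cc1 | starting material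
7 | 5,6,7-trimethoxy-2-(4-methoxyphenyl)-3-nitrochromane-4,8-diol (racemic, diastereomer mixture, configuration not defined) | COc1ccc(cc1)C1Oc2c(O)c(OC)c(OC)c(OC)c2C(O)C1[N+](=O)[O-] | intermediate
8 | rac-5,6,7-trimethoxy-2-(4-methoxyphenyl)-3-nitro-2H-chromen-8-ol (racemic at C2) | COc1ccc(cc1)C1Oc2c(O)c(OC)c(OC)c(OC)c2C=C1[N+](=O)[O-] | intermediate
9 | rac-3,4-epoxy-5,6,7-trimethoxy-2-(4-methoxyphenyl)-3-nitrochroman-8-ol (epoxide oxygen anti to the 2-aryl group; racemate, one enantiomer drawn) | COc1ccc(cc1)[C@@H]1Oc2c(O)c(OC)c(OC)c(OC)c2[C@H]2O[C@@]12[N+](=O)[O-] | intermediate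
10 | 4-hydroperoxy-8-hydroxy-5,6,7-trimethoxy-2-(4-methoxyphenyl)chroman-3-one (racemic, diastereomer mixture, configuration not defined) | COc1ccc(cc1)C1Oc2c(O)c(OC)c(OC)c(OC)c2C(OO)C1=O | intermediate
11 | 3,8-dihydroxy-5,6,7-trimethoxy-2-(4-methoxyphenyl)-4H-chromen-4-one (achiral) | COc1ccc(-c2oc3c(O)c(OC)c(OC)c(OC)c3c(=O)c2O)cc1 | target

**Totals**
Total step count: 4. Longest linear sequence: 4 steps (1 → 3 → 5 → 8 → 11).

**Steps most likely to fail, with fallbacks**

Step 4. The electron-rich 8-phenoxide and hydroperoxy ketone 10 are exposed to alkaline peroxide, so over-oxidation or C3–C4 cleavage can compete. The fallback sets out from 8 and comes back at 11, replacing peroxide by DMSO as the terminal oxidant. Anhydrous epoxidation (t-BuOOH, DBU, THF, 0 °C) gives nitro-epoxide 9, which is now isolated. Warming 9 in DMSO with NaHCO3 (60 °C) lets the sulfoxide oxygen open the epoxide at benzylic C4 while nitrite leaves from C3. This gives dimethyl{[8-hydroxy-5,6,7-trimethoxy-2-(4-methoxyphenyl)-3-oxochroman-4-yl]oxy}sulfonium nitrite F1 (not isolated), which loses dimethyl sulfide in a Kornblum oxidation to the 3,4-dione tautomer of 11.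

Step 3. The hydrogen-bonded catecholate of 5 may be a poor oxa-Michael donor or air-sensitive, and the aldehyde is flanked by two substituents. The fallback sets out from 5 and comes back at 8, masking the 3-OH first. The dianion (NaH, 2.2 equiv, DMSO) is alkylated with MOMCl (1.0 equiv) at the more basic, non-chelated 3-phenoxide to give 2-hydroxy-4,5,6-trimethoxy-3-(methoxymethoxy)benzaldehyde F2. DABCO with 6 then gives, through 5,6,7-trimethoxy-8-(methoxymethoxy)-2-(4-methoxyphenyl)-3-nitrochroman-4-ol F3 (not isolated), rac-5,6,7-trimethoxy-8-(methoxymethoxy)-2-(4-methoxyphenyl)-3-nitro-2H-chromene F4. HCl in MeOH at rt removes the acetal and returns 8.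

Step 2. Lewis-acid formylation of a free, chelating catechol risks a titanium catecholate that does not react, a cyclic orthoformate, or demethylation next to the new aldehyde. The fallback sets out from 3 and comes back at 5, replacing electrophilic substitution by directed ortho-metalation. MOMCl and i-Pr2NEt in CH2Cl2 give 1,2-bis(methoxymethoxy)-3,4,5-trimethoxybenzene F5. n-BuLi/TMEDA in THF at 0 °C lithiates the only ring C–H to [2,3-bis(methoxymethoxy)-4,5,6-trimethoxyphenyl]lithium F6. A DMF quench gives 2,3-bis(methoxymethoxy)-4,5,6-trimethoxybenzaldehyde F7, and HCl in MeOH at 50 °C gives 5.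

**Further compounds**
F1 | step 4 | dimethyl{[8-hydroxy-5,6,7-trimethoxy-2-(4-methoxyphenyl)-3-oxochroman-4-yl]oxy}sulfonium nitrite (racemic, diastereomer mixture) | COc1ccc(cc1)C1Oc2c(O)c(OC)c(OC)c(OC)c2C(O[S+](C)C)C1=O.[O-]N=O
F2 | step 3 | 2-hydroxy-4,5,6-trimethoxy-3-(methoxymethoxy)benzaldehyde | COCOc1c(O)c(C=O)c(OC)c(OC)c1OC
F3 | step 3 | 5,6,7-trimethoxy-8-(methoxymethoxy)-2-(4-methoxyphenyl)-3-nitrochroman-4-ol (racemic, diastereomer mixture) | COCOc1c(OC)c(OC)c(OC)c2C(O)C([N+](=O)[O-])C(c3ccc(OC)cc3)Oc12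
F4 | step 3 | rac-5,6,7-trimethoxy-8-(methoxymethoxy)-2-(4-methoxyphenyl)-3-nitro-2H-chromene | COCOc1c(OC)c(OC)c(OC)c2C=C([N+](=O)[O-])C(c3ccc(OC)cc3)Oc12
F5 | step 2 | 1,2-bis(methoxymethoxy)-3,4,5-trimethoxybenzene | COCOc1cc(OC)c(OC)c(OC)c1OCOC
F6 | step 2 | [2,3-bis(methoxymethoxy)-4,5,6-trimethoxyphenyl]lithium | COCOc1c([Li])c(OC)c(OC)c(OC)c1OCOC
F7 | step 2 | 2,3-bis(methoxymethoxy)-4,5,6-trimethoxybenzaldehyde | COCOc1c(OCOC)c(OC)c(OC)c(OC)c1C=O
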